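**Strategy.** The cyclohexene ring is disconnected across C1–C10 and C11–C12 (briarane numbering: C1 = methyl-bearing quaternary ring-fusion carbon, C10 = neighbouring ring-fusion CH, C11=C12 = ring olefin). C1, flanked by the oxygenated carbons C2 and C14, is a latent 2-methyl-1,3-dicarbonyl nucleophile; C11 is a latent nitronate. One base-mediated double Michael reaction (anionic formal [4+2]) of a vinyl β-keto thioester with a glyceraldehyde-derived nitroalkene forges both bonds, the ring, the quaternary centre and C10. The C11 nitro group is then turned into the methyl-bearing olefin carbon; a chromium-mediated coupling and ring-closing metathesis add butenolide and ten-membered ring.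

Key step: step 4

Remark: positions are named by briarane numbering (C2 butanoyloxy carbon, C5=C6 olefin of the ten-membered ring, C7 lactone carbinol carbon, C8 butenolide β-carbon, C9 hydroxyl carbon, C14 acetoxy carbon); (S)-2,2-dimethyl-1,3-dioxolane-4-carbaldehyde, (S)-3-hydroxyoxolan-2-one and 4-bromo-2-methylbut-1-ene are taken as purchasable. The nitro-bearing carbon C11 in 8–11 is drawn as the expected epimer; its configuration is erased in step 7.

**Step 1**
Reactants: 1 S-ethyl propanethioate; 2 acrolein (prop-2-enal)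
Product: 3 S-ethyl 3-hydroxy-2-methylpent-4-enethioate (racemic mixture of diastereomers)
Conditions: LiN(iPr)2, THF, −78 °C; then 2; aq. NH4Cl
Reagents that add atoms: none
Why: Aldol addition of the lithium thioester enolate to the aldehyde carbon of acrolein (1,2-addition at −78 °C); the two new stereocentres need no control because one is oxidised in step 2 and the other is epimerisable until step 4.

**Step 2**
Reactants: 3 S-ethyl 3-hydroxy-2-methylpent-4-enethioate
Product: 4 S-ethyl 2-methyl-3-oxopent-4-enethioate (racemic, used at once)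
Conditions: Dess–Martin periodinane, NaHCO3, CH2Cl2, 0 °C
Reagents that add atoms: none
Why: Dess–Martin oxidation of the allylic β-hydroxy thioester gives the α-methyl Nazarov-type vinyl β-keto thioester under neutral conditions that spare the thioester and the polymerisation-prone enone.

**Step 3**
Reactants: 5 (S)-2,2-dimethyl-1,3-dioxolane-4-carbaldehyde
Product: 7 (4R)-2,2-dimethyl-4-[(E)-2-nitroethenyl]-1,3-dioxolane, via nitroaldol adduct 6 (not isolated)
Conditions: MeNO2, Et3N (cat.), 0 °C to rt; then MsCl, Et3N, CH2Cl2, −20 °C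
Reagents that add atoms: nitromethane, C[N+](=O)[O-]
Why: Henry reaction followed by mesylation–elimination gives the (E)-nitroalkene; the dioxolane stereocentre comes unchanged from 5 (the descriptor changes from S to R only through the priority rules).

**Step 4**
Reactants: 4 S-ethyl 2-methyl-3-oxopent-4-enethioate; 7 (4R)-2,2-dimethyl-4-[(E)-2-nitroethenyl]-1,3-dioxolane
Product: 9 S-ethyl (1R,2R,3R)-2-[(4R)-2,2-dimethyl-1,3-dioxolan-4-yl]-1-methyl-3-nitro-6-oxocyclohexane-1-carbothioate, via acyclic Michael adduct 8 (not isolated)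
Conditions: Cs2CO3 (0.3 equiv), CH2Cl2, 0 °C to rt, slow addition of 4
Reagents that add atoms: none
Why: Cs2CO3 generates the cation-bridged (Z)-enolate of 4, whose carbon C1 adds to the nitro-activated β-carbon C10 of 7 (Michael addition, C1–C10 bond), and the nitronate carbon C11 so formed then adds to the terminal carbon C12 of the vinyl ketone (second Michael addition, C11–C12 bond). The closest known reaction type is the base-mediated double Michael annulation (anionic formal [4+2]) of Nazarov-type γ,δ-unsaturated β-keto esters with nitroalkenes or enones. The six-membered ring closes in the 6-endo-trig mode. C10 should be set by the dioxolane stereocentre (Felkin–Anh attack anti to the C–O bond of the γ-alkoxy nitroalkene), C1 by an endo-type arrangement in which the nitro group lies under the enolate oxygen and the thioester points away from the dioxolane, so that it ends trans to it, and C11 is inconsequential. The step needs attack of the hindered enolate on 7 in preference to self-condensation with the vinyl ketone of a second molecule of 4; the much higher electrophilicity of the nitroalkene and the slow addition of 4 should secure this.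

**Step 5**
Reactants: 9 S-ethyl (1R,2R,3R)-2-[(4R)-2,2-dimethyl-1,3-dioxolan-4-yl]-1-methyl-3-nitro-6-oxocyclohexane-1-carbothioate
Product: 10 S-ethyl (1R,2R,3R,6S)-2-[(4R)-2,2-dimethyl-1,3-dioxolan-4-yl]-6-hydroxy-1-methyl-3-nitrocyclohexane-1-carbothioate
Conditions: (R)-2-methyl-CBS-oxazaborolidine (20 mol%), BH3·SMe2, THF, −20 °C; MeOH
Reagents that add atoms: none
Why: Corey–Bakshi–Shibata reduction; the catalyst distinguishes the quaternary C1 side (large) from the CH2 side (small) of the ring ketone and should deliver hydride to give the 14S carbinol, trans to the C1 methyl group, while thioester and nitro group are inert to borane at this temperature.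

**Step 6**
Reactants: 10 S-ethyl (1R,2R,3R,6S)-2-[(4R)-2,2-dimethyl-1,3-dioxolan-4-yl]-6-hydroxy-1-methyl-3-nitrocyclohexane-1-carbothioate
Product: 11 S-ethyl (1R,2R,3R,6S)-6-(acetyloxy)-2-[(4R)-2,2-dimethyl-1,3-dioxolan-4-yl]-1-methyl-3-nitrocyclohexane-1-carbothioate
Conditions: Ac2O, pyridine, DMAP (cat.), CH2Cl2, rt
Reagents that add atoms: acetic anhydride, CC(=O)OC(C)=O
Why: DMAP-catalysed acylation installs the C14 acetate of the target at once; pyridine is too weak a base to form the nitronate.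

**Step 7**
Reactants: 11 S-ethyl (1R,2R,3R,6S)-6-(acetyloxy)-2-[(4R)-2,2-dimethyl-1,3-dioxolan-4-yl]-1-methyl-3-nitrocyclohexane-1-carbothioate
Product: 12 S-ethyl (1R,2S,6S)-6-(acetyloxy)-2-[(4R)-2,2-dimethyl-1,3-dioxolan-4-yl]-1-methyl-3-oxocyclohexane-1-carbothioate
Conditions: NaNO2, AcOH, DMSO–H2O, 35 °C
Reagents that add atoms: water, O
Why: Nitrite-mediated Nef reaction of the secondary nitro group (nitrosation to the pseudonitrole, then hydrolysis) gives the C11 ketone under weakly acidic conditions that should leave acetate, thioester, acetonide and the C10 stereocentre untouched.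

**Step 8**
Reactants: 12 S-ethyl (1R,2S,6S)-6-(acetyloxy)-2-[(4R)-2,2-dimethyl-1,3-dioxolan-4-yl]-1-methyl-3-oxocyclohexane-1-carbothioate
Product: 13 S-ethyl (1R,2S,6S)-6-(acetyloxy)-2-[(4R)-2,2-dimethyl-1,3-dioxolan-4-yl]-1-methyl-3-[(trifluoromethanesulfonyl)oxy]cyclohex-3-ene-1-carbothioate
Conditions: KN(SiMe3)2 (1.05 equiv), THF, −78 °C; then Comins' reagent
Reagents that add atoms: N-(5-chloropyridin-2-yl)bis(trifluoromethanesulfonimide) (Comins' reagent), FC(F)(F)S(=O)(=O)N(c1ccc(Cl)cn1)S(=O)(=O)C(F)(F)F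
Why: Kinetic deprotonation occurs at the unhindered C12 methylene, not at the C10 methine next to the quaternary carbon, and O-triflation fixes the C11=C12 double bond; the ketone is several pKa units more acidic than the acetate and the thioester has no α-hydrogen.

**Step 9**
Reactants: 13 S-ethyl (1R,2S,6S)-6-(acetyloxy)-2-[(4R)-2,2-dimethyl-1,3-dioxolan-4-yl]-1-methyl-3-[(trifluoromethanesulfonyl)oxy]cyclohex-3-ene-1-carbothioate
Product: 14 S-ethyl (1R,2S,6S)-6-(acetyloxy)-2-[(4R)-2,2-dimethyl-1,3-dioxolan-4-yl]-1,3-dimethylcyclohex-3-ene-1-carbothioate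
Conditions: SnMe4, Pd(PPh3)4 (5 mol%), LiCl, DMF, 60 °C
Reagents that add atoms: tetramethylstannane, C[Sn](C)(C)C
Why: Stille coupling of the alkenyl triflate with tetramethyltin installs the C11 methyl group with the olefin position fixed; without a copper cofactor the thioester does not couple.

**Step 10**
Reactants: 14 S-ethyl (1R,2S,6S)-6-(acetyloxy)-2-[(4R)-2,2-dimethyl-1,3-dioxolan-4-yl]-1,3-dimethylcyclohex-3-ene-1-carbothioate; 15 4-bromo-2-methylbut-1-ene
Product: 17 (1S,5S,6R)-5-[(4R)-2,2-dimethyl-1,3-dioxolan-4-yl]-4,6-dimethyl-6-(4-methylpent-4-enoyl)cyclohex-3-en-1-yl acetate, via alkylzinc bromide 16 (not isolated)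
Conditions: 15, Zn, LiCl, THF, 50 °C; then 14, PdCl2(PPh3)2 (5 mol%), toluene, rt
Reagents that add atoms: none
Why: Fukuyama coupling of the thioester with the alkylzinc bromide (zinc insertion into the bromide) gives the C2 ketone and the C2–C3 bond in one step, with acetate, acetonide and olefins tolerated.

**Step 11**
Reactants: 17 (1S,5S,6R)-5-[(4R)-2,2-dimethyl-1,3-dioxolan-4-yl]-4,6-dimethyl-6-(4-methylpent-4-enoyl)cyclohex-3-en-1-yl acetate
Product: 18 (1S,5S,6S)-5-[(4R)-2,2-dimethyl-1,3-dioxolan-4-yl]-6-[(1R)-1-hydroxy-4-methylpent-4-en-1-yl]-4,6-dimethylcyclohex-3-en-1-yl acetate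
Conditions: (S)-2-methyl-CBS-oxazaborolidine, catecholborane, toluene, −78 to −40 °C
Reagents that add atoms: none
Why: Corey–Bakshi–Shibata reduction of a ketone flanked by a quaternary carbon (large) and a CH2 chain (small) should give the 2R carbinol under catalyst control; catecholborane does not hydroborate the olefins.

**Step 12**
Reactants: 18 (1S,5S,6S)-5-[(4R)-2,2-dimethyl-1,3-dioxolan-4-yl]-6-[(1R)-1-hydroxy-4-methylpent-4-en-1-yl]-4,6-dimethylcyclohex-3-en-1-yl acetate
Product: 19 (1R)-1-[(1S,2S,6S)-6-(acetyloxy)-2-[(4R)-2,2-dimethyl-1,3-dioxolan-4-yl]-1,3-dimethylcyclohex-3-en-1-yl]-4-methylpent-4-en-1-yl butanoate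
Conditions: (PrCO)2O, Et3N, DMAP, CH2Cl2, 0 °C to rt
Reagents that add atoms: butanoic anhydride, CCCC(=O)OC(=O)CCC
Why: DMAP-catalysed acylation installs the C2 butanoate of the target; acylation should outrun 1,3-acetyl migration from the C14 oxygen.

**Step 13**
Reactants: 19 (1R)-1-[(1S,2S,6S)-6-(acetyloxy)-2-[(4R)-2,2-dimethyl-1,3-dioxolan-4-yl]-1,3-dimethylcyclohex-3-en-1-yl]-4-methylpent-4-en-1-yl butanoate
Product: 20 (1R)-1-[(1S,2S,6S)-6-(acetyloxy)-2-formyl-1,3-dimethylcyclohex-3-en-1-yl]-4-methylpent-4-en-1-yl butanoate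
Conditions: H5IO6, EtOAc, rt
Reagents that add atoms: none
Why: Periodic acid hydrolyses the terminal acetonide and cleaves the diol in one pot (glycol cleavage) to reveal the C9 aldehyde, which is used directly because it is β,γ-unsaturated and α-branched.

**Step 14**
Reactants: 21 (S)-3-hydroxyoxolan-2-one ((S)-α-hydroxy-γ-butyrolactone)
Product: 23 methyl (2S)-2-hydroxy-4-(phenylselanyl)butanoate, via sodium carboxylate 22 (not isolated)
Conditions: (PhSe)2, Na, THF, reflux; then 21, THF–DMPU, 80 °C; then MeI, rt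
Reagents that add atoms: diphenyl diselenide, c1ccc(cc1)[Se][Se]c1ccccc1; iodomethane, CI
Why: SN2 opening of the lactone at its O–CH2 carbon by the soft selenolate, then O-methylation of the carboxylate; the stereocentre is not involved and the selenide is a masked vinyl group.

**Step 15**
Reactants: 23 methyl (2S)-2-hydroxy-4-(phenylselanyl)butanoate
Product: 24 methyl (2S)-4-(phenylselanyl)-2-(propanoyloxy)butanoate
Conditions: EtCOCl, pyridine, CH2Cl2, 0 °C
Reagents that add atoms: propanoyl chloride, CCC(=O)Cl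
Why: O-acylation supplies the three carbons C17, C18 and C19 of the butenolide.

**Step 16**
Reactants: 24 methyl (2S)-4-(phenylselanyl)-2-(propanoyloxy)butanoate
Product: 25 (5S)-4-hydroxy-3-methyl-5-[2-(phenylselanyl)ethyl]furan-2(5H)-one
Conditions: LiN(SiMe3)2 (2.2 equiv), THF, −78 to 0 °C; aq. HCl
Reagents that add atoms: none
Why: Dieckmann cyclisation of the O-acyl α-hydroxy ester (propanoate enolate onto the methyl ester) gives the 3-methyltetronic acid, trapped as its enolate; the saturated side chain keeps the C7 hydrogen no more acidic than in O-acyl lactates, which cyclise with retention.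

**Step 17**
Reactants: 25 (5S)-4-hydroxy-3-methyl-5-[2-(phenylselanyl)ethyl]furan-2(5H)-one
Product: 26 (2S)-4-methyl-5-oxo-2-[2-(phenylselanyl)ethyl]-2,5-dihydrofuran-3-yl trifluoromethanesulfonate
Conditions: PhNTf2, Et3N, CH2Cl2, 0 °C to rt
Reagents that add atoms: N-phenylbis(trifluoromethanesulfonimide), FC(F)(F)S(=O)(=O)N(c1ccccc1)S(=O)(=O)C(F)(F)F
Why: O-triflation of the acidic tetronic acid gives the alkenyl triflate at C8; the mild triflating agent does not touch the selenide.

**Step 18**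
Reactants: 20 (1R)-1-[(1S,2S,6S)-6-(acetyloxy)-2-formyl-1,3-dimethylcyclohex-3-en-1-yl]-4-methylpent-4-en-1-yl butanoate; 26 (2S)-4-methyl-5-oxo-2-[2-(phenylselanyl)ethyl]-2,5-dihydrofuran-3-yl trifluoromethanesulfonate
Product: 27 (1R)-1-[(1S,2S,6S)-6-(acetyloxy)-2-{(R)-hydroxy[(2S)-4-methyl-5-oxo-2-[2-(phenylselanyl)ethyl]-2,5-dihydrofuran-3-yl]methyl}-1,3-dimethylcyclohex-3-en-1-yl]-4-methylpent-4-en-1-yl butanoate
Conditions: CrCl2 (6 equiv), NiCl2 (2 mol%), DMF–THF, rt
Reagents that add atoms: none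
Why: Nozaki–Hiyama–Kishi reaction (zerovalent nickel inserts into the alkenyl triflate, transmetalation gives an alkenylchromium species that adds only to the aldehyde) forms C8–C9; Felkin–Anh addition anti to the quaternary C1 substituent of the α-branched aldehyde should give the 9R carbinol, and the non-basic medium spares the esters, the lactone and the C10 stereocentre.

**Step 19**
Reactants: 27 (1R)-1-[(1S,2S,6S)-6-(acetyloxy)-2-{(R)-hydroxy[(2S)-4-methyl-5-oxo-2-[2-(phenylselanyl)ethyl]-2,5-dihydrofuran-3-yl]methyl}-1,3-dimethylcyclohex-3-en-1-yl]-4-methylpent-4-en-1-yl butanoate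
Product: 29 (1R)-1-[(1S,2S,6S)-6-(acetyloxy)-2-{(R)-[(2S)-2-ethenyl-4-methyl-5-oxo-2,5-dihydrofuran-3-yl](hydroxy)methyl}-1,3-dimethylcyclohex-3-en-1-yl]-4-methylpent-4-en-1-yl butanoate, via selenoxide 28 (not isolated)
Conditions: H2O2 (30% aq.), pyridine, CH2Cl2, 0 to 40 °C
Reagents that add atoms: none
Why: Oxidation to the selenoxide and syn-elimination toward its only β-carbon (C6) unveils the vinyl group after the tetronic acid chemistry is over, under neutral conditions that leave the now allylic C7 hydrogen untouched.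

**Step 20**
Reactants: 29 (1R)-1-[(1S,2S,6S)-6-(acetyloxy)-2-{(R)-[(2S)-2-ethenyl-4-methyl-5-oxo-2,5-dihydrofuran-3-yl](hydroxy)methyl}-1,3-dimethylcyclohex-3-en-1-yl]-4-methylpent-4-en-1-yl butanoate
Product: 30 CNP0293221.1 (target)
Conditions: second-generation Hoveyda–Grubbs catalyst RuCl2(H2IMes)(=CH–C6H4-2-OiPr) (10 mol%), 1,4-benzoquinone (10 mol%), toluene (1 mM), 80 °C
Reagents that add atoms: none
Why: Ring-closing metathesis between the vinyl group on C7 and the 1,1-disubstituted olefin closes the ten-membered ring at C5=C6 with loss of ethene; the ring size should enforce the Z (cis-cyclodecene) geometry, and high dilution disfavours oligomers.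

**Compound list**

1 | S-ethyl propanethioate | CCC(=O)SCC | starting material
2 | acrolein | C=CC=O | starting material
3 | S-ethyl 3-hydroxy-2-methylpent-4-enethioate (racemic, diastereomer mixture) | CCSC(=O)C(C)C(O)C=C | intermediate
4 | S-ethyl 2-methyl-3-oxopent-4-enethioate (racemic) | CCSC(=O)C(C)C(=O)C=C | intermediate
5 | (S)-2,2-dimethyl-1,3-dioxolane-4-carbaldehyde | O=C[C@@H]1COC(C)(C)O1 | starting material
6 | 1-[(4S)-2,2-dimethyl-1,3-dioxolan-4-yl]-2-nitroethan-1-ol (carbinol epimers) | [O-][N+](=O)CC(O)[C@@H]1COC(C)(C)O1 | intermediate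
7 | (4R)-2,2-dimethyl-4-[(E)-2-nitroethenyl]-1,3-dioxolane | [O-][N+](=O)/C=C/[C@@H]1COC(C)(C)O1 | intermediate
8 | S-ethyl (2R)-2-[(1R)-1-[(4R)-2,2-dimethyl-1,3-dioxolan-4-yl]-2-nitroethyl]-2-methyl-3-oxopent-4-enethioate | CCSC(=O)[C@@](C)(C(=O)C=C)[C@@H]([C@@H]1COC(C)(C)O1)C[N+](=O)[O-] | intermediate
9 | S-ethyl (1R,2R,3R)-2-[(4R)-2,2-dimethyl-1,3-dioxolan-4-yl]-1-methyl-3-nitro-6-oxocyclohexane-1-carbothioate | CCSC(=O)[C@]1(C)[C@@H]([C@@H]2COC(C)(C)O2)[C@H]([N+](=O)[O-])CCC1=O | intermediate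
10 | S-ethyl (1R,2R,3R,6S)-2-[(4R)-2,2-dimethyl-1,3-dioxolan-4-yl]-6-hydroxy-1-methyl-3-nitrocyclohexane-1-carbothioate | CCSC(=O)[C@]1(C)[C@@H]([C@@H]2COC(C)(C)O2)[C@H]([N+](=O)[O-])CC[C@@H]1O | intermediate
11 | S-ethyl (1R,2R,3R,6S)-6-(acetyloxy)-2-[(4R)-2,2-dimethyl-1,3-dioxolan-4-yl]-1-methyl-3-nitrocyclohexane-1-carbothioate | CCSC(=O)[C@]1(C)[C@@H]([C@@H]2COC(C)(C)O2)[C@H]([N+](=O)[O-])CC[C@@H]1OC(C)=O | intermediate
12 | S-ethyl (1R,2S,6S)-6-(acetyloxy)-2-[(4R)-2,2-dimethyl-1,3-dioxolan-4-yl]-1-methyl-3-oxocyclohexane-1-carbothioate | CCSC(=O)[C@]1(C)[C@@H]([C@@H]2COC(C)(C)O2)C(=O)CC[C@@H]1OC(C)=O | intermediate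
13 | S-ethyl (1R,2S,6S)-6-(acetyloxy)-2-[(4R)-2,2-dimethyl-1,3-dioxolan-4-yl]-1-methyl-3-[(trifluoromethanesulfonyl)oxy]cyclohex-3-ene-1-carbothioate | CCSC(=O)[C@]1(C)[C@@H]([C@@H]2COC(C)(C)O2)C(OS(=O)(=O)C(F)(F)F)=CC[C@@H]1OC(C)=O | intermediate
14 | S-ethyl (1R,2S,6S)-6-(acetyloxy)-2-[(4R)-2,2-dimethyl-1,3-dioxolan-4-yl]-1,3-dimethylcyclohex-3-ene-1-carbothioate | CCSC(=O)[C@]1(C)[C@@H]([C@@H]2COC(C)(C)O2)C(C)=CC[C@@H]1OC(C)=O | intermediate
15 | 4-bromo-2-methylbut-1-ene | C=C(C)CCBr | starting material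
16 | (3-methylbut-3-en-1-yl)zinc bromide | C=C(C)CC[Zn]Br | intermediate
17 | (1S,5S,6R)-5-[(4R)-2,2-dimethyl-1,3-dioxolan-4-yl]-4,6-dimethyl-6-(4-methylpent-4-enoyl)cyclohex-3-en-1-yl acetate | C=C(C)CCC(=O)[C@]1(C)[C@@H]([C@@H]2COC(C)(C)O2)C(C)=CC[C@@H]1OC(C)=O | intermediate
18 | (1S,5S,6S)-5-[(4R)-2,2-dimethyl-1,3-dioxolan-4-yl]-6-[(1R)-1-hydroxy-4-methylpent-4-en-1-yl]-4,6-dimethylcyclohex-3-en-1-yl acetate | C=C(C)CC[C@@H](O)[C@]1(C)[C@@H]([C@@H]2COC(C)(C)O2)C(C)=CC[C@@H]1OC(C)=O | intermediate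
19 | (1R)-1-[(1S,2S,6S)-6-(acetyloxy)-2-[(4R)-2,2-dimethyl-1,3-dioxolan-4-yl]-1,3-dimethylcyclohex-3-en-1-yl]-4-methylpent-4-en-1-yl butanoate | C=C(C)CC[C@@H](OC(=O)CCC)[C@]1(C)[C@@H]([C@@H]2COC(C)(C)O2)C(C)=CC[C@@H]1OC(C)=O | intermediate
20 | (1R)-1-[(1S,2S,6S)-6-(acetyloxy)-2-formyl-1,3-dimethylcyclohex-3-en-1-yl]-4-methylpent-4-en-1-yl butanoate | C=C(C)CC[C@@H](OC(=O)CCC)[C@]1(C)[C@@H](C=O)C(C)=CC[C@@H]1OC(C)=O | intermediate
21 | (S)-3-hydroxyoxolan-2-one | O[C@H]1CCOC1=O | starting material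
22 | sodium (2S)-2-hydroxy-4-(phenylselanyl)butanoate | O[C@@H](CC[Se]c1ccccc1)C(=O)[O-].[Na+] | intermediate
23 | methyl (2S)-2-hydroxy-4-(phenylselanyl)butanoate | O[C@@H](CC[Se]c1ccccc1)C(=O)OC | intermediate
24 | methyl (2S)-4-(phenylselanyl)-2-(propanoyloxy)butanoate | CCC(=O)O[C@@H](CC[Se]c1ccccc1)C(=O)OC | intermediate
25 | (5S)-4-hydroxy-3-methyl-5-[2-(phenylselanyl)ethyl]furan-2(5H)-one | CC1=C(O)[C@H](CC[Se]c2ccccc2)OC1=O | intermediate
26 | (2S)-4-methyl-5-oxo-2-[2-(phenylselanyl)ethyl]-2,5-dihydrofuran-3-yl trifluoromethanesulfonate | CC1=C(OS(=O)(=O)C(F)(F)F)[C@H](CC[Se]c2ccccc2)OC1=O | intermediate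
27 | (1R)-1-[(1S,2S,6S)-6-(acetyloxy)-2-{(R)-hydroxy[(2S)-4-methyl-5-oxo-2-[2-(phenylselanyl)ethyl]-2,5-dihydrofuran-3-yl]methyl}-1,3-dimethylcyclohex-3-en-1-yl]-4-methylpent-4-en-1-yl butanoate | C=C(C)CC[C@@H](OC(=O)CCC)[C@]1(C)[C@@H]([C@@H](O)C2=C(C)C(=O)O[C@H]2CC[Se]c3ccccc3)C(C)=CC[C@@H]1OC(C)=O | intermediate
28 | selenoxide of 27 (phenylseleninyl in place of phenylselanyl, selenium epimers) | C=C(C)CC[C@@H](OC(=O)CCC)[C@]1(C)[C@@H]([C@@H](O)C2=C(C)C(=O)O[C@H]2CC[Se](=O)c3ccccc3)C(C)=CC[C@@H]1OC(C)=O | intermediate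
29 | (1R)-1-[(1S,2S,6S)-6-(acetyloxy)-2-{(R)-[(2S)-2-ethenyl-4-methyl-5-oxo-2,5-dihydrofuran-3-yl](hydroxy)methyl}-1,3-dimethylcyclohex-3-en-1-yl]-4-methylpent-4-en-1-yl butanoate | C=C(C)CC[C@@H](OC(=O)CCC)[C@]1(C)[C@@H]([C@@H](O)C2=C(C)C(=O)O[C@H]2C=C)C(C)=CC[C@@H]1OC(C)=O | intermediate
30 | CNP0293221.1: 14-O-acetyl-2-O-butanoyl-9-hydroxy briarane with 5Z and 11 olefins and the C7–O/C8=C17 α-methylbutenolide, (1S,2R,7S,9R,10S,14S) in briarane numbering | CCCC(=O)O[C@@H]1CC/C(C)=C\[C@@H]2OC(=O)C(C)=C2[C@H](O)[C@H]2C(C)=CC[C@H](OC(C)=O)[C@@]21C | target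

**Total step count:** 20. **Longest linear sequence:** 15 steps (1, 2, 4–13, 18–20).

**Steps most likely to fail**

Step 4 (loss of diastereocontrol at the quaternary carbon C1, or consumption of 4 by self-condensation through its vinyl ketone). The annulation would be run as a Diels–Alder reaction instead. Setting out from 4, soft enolisation and silylation (TBSOTf, Et3N, CH2Cl2, −78 °C) should give S-ethyl (2Z)-3-[(tert-butyldimethylsilyl)oxy]-2-methylpenta-2,4-dienethioate F1. Heating F1 with 7 in toluene should give the cyclohexenyl silyl ether F2 by endo addition of the nitro group on the face anti to the dioxolane oxygen; both bonds form suprafacially, so the C1/C10 relation follows from the diene geometry. HF·pyridine (THF, 0 °C) would cleave the silyl enol ether, and the route is rejoined at 9.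

Step 20 (oligomerisation in place of closure of the strained ten-membered ring, or formation of the E ring olefin). The order of the two fragment unions would be reversed so that the ring is closed by the chromium-mediated coupling. Setting out from 26, H2O2/pyridine would give the vinyl triflate F3. Cross-metathesis of F3 with 19 (second-generation Hoveyda–Grubbs catalyst, CH2Cl2, 40 °C) would give the trisubstituted olefin, of which the Z isomer F4 is kept after chromatography; this intermolecular metathesis is not expected to favour Z, which is the weakness of this fallback. H5IO6 in EtOAc would then give the aldehyde F5, and an intramolecular Nozaki–Hiyama–Kishi reaction (CrCl2, NiCl2 cat., DMF, high dilution) would close the ring at C8–C9 and come back to the route at 30.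

Step 18 (poor facial selectivity at C9, or erosion of the α-stereocentre C10 of aldehyde 20). The carbinol centre would be set by reduction instead of by the C–C bond formation. Setting out from the C9 epimer mixture of 27, Dess–Martin periodinane with NaHCO3 would give the C9 ketone F6. 2-Methyl-CBS-oxazaborolidine (enantiomer as required) with catecholborane (toluene, −78 °C), with the butenolide carbon as the large sp2 substituent, should return the 9R alcohol under catalyst control, and the route is rejoined at 27.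

**Further compounds**

F1 | step 4 | S-ethyl (2Z)-3-[(tert-butyldimethylsilyl)oxy]-2-methylpenta-2,4-dienethioate | CCSC(=O)/C(C)=C(/C=C)O[Si](C)(C)C(C)(C)C
F2 | step 4 | S-ethyl (1R,5R,6R)-2-[(tert-butyldimethylsilyl)oxy]-6-[(4R)-2,2-dimethyl-1,3-dioxolan-4-yl]-1-methyl-5-nitrocyclohex-2-ene-1-carbothioate | CCSC(=O)[C@]1(C)[C@@H]([C@@H]2COC(C)(C)O2)[C@H]([N+](=O)[O-])CC=C1O[Si](C)(C)C(C)(C)C
F3 | step 20 | (2S)-2-ethenyl-4-methyl-5-oxo-2,5-dihydrofuran-3-yl trifluoromethanesulfonate | CC1=C(OS(=O)(=O)C(F)(F)F)[C@H](C=C)OC1=O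
F4 | step 20 | (1R,4Z)-1-[(1S,2S,6S)-6-(acetyloxy)-2-[(4R)-2,2-dimethyl-1,3-dioxolan-4-yl]-1,3-dimethylcyclohex-3-en-1-yl]-4-methyl-5-[(2S)-4-methyl-5-oxo-3-[(trifluoromethanesulfonyl)oxy]-2,5-dihydrofuran-2-yl]pent-4-en-1-yl butanoate | CCCC(=O)O[C@H](CC/C(C)=C\[C@@H]2OC(=O)C(C)=C2OS(=O)(=O)C(F)(F)F)[C@]1(C)[C@@H]([C@@H]3COC(C)(C)O3)C(C)=CC[C@@H]1OC(C)=O
F5 | step 20 | (1R,4Z)-1-[(1S,2S,6S)-6-(acetyloxy)-2-formyl-1,3-dimethylcyclohex-3-en-1-yl]-4-methyl-5-[(2S)-4-methyl-5-oxo-3-[(trifluoromethanesulfonyl)oxy]-2,5-dihydrofuran-2-yl]pent-4-en-1-yl butanoate | CCCC(=O)O[C@H](CC/C(C)=C\[C@@H]2OC(=O)C(C)=C2OS(=O)(=O)C(F)(F)F)[C@]1(C)[C@@H](C=O)C(C)=CC[C@@H]1OC(C)=O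
F6 | step 18 | (1R)-1-[(1S,2S,6S)-6-(acetyloxy)-1,3-dimethyl-2-{(2S)-4-methyl-5-oxo-2-[2-(phenylselanyl)ethyl]-2,5-dihydrofuran-3-carbonyl}cyclohex-3-en-1-yl]-4-methylpent-4-en-1-yl butanoate | C=C(C)CC[C@@H](OC(=O)CCC)[C@]1(C)[C@@H](C(=O)C2=C(C)C(=O)O[C@H]2CC[Se]c3ccccc3)C(C)=CC[C@@H]1OC(C)=O
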